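**Retrosynthetic overview**

1. Labels: ring X is the central benzene (Xa carries O1 of furan 1, Xb H, Xc carries O1′ of furan 2, Xd carries C3′, Xe carries C11H2, Xf carries C3). Furan 1 is O1–C2–C3, furan 2 is O1′–C2′–C3′. The seven-membered ring is C3–Y1–Y6–C10–C11–Xe–Xf; ring Y is Y1…Y6; ring W is the 2,4-dioxygenated aryl on C10.
2. The strategy rests on ring Y: a resorcinol with hydroxyls on Y3 and Y5, furan-1 C3 on Y1 and C10 on Y6, which is the folded chain Y1(=O)–Y6–Y5(=O)–Y4–Y3(=O)–Y2H3. After removal of six O-methyl groups (BBr3), ring Y is opened at bond Y1–Y2 to a 2-methyl-4-pyranone fused to the seven-membered ring on the Y1/Y6 edge.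
3. The pyranone comes from an enolised 2-acetylcycloheptanone and MeC(OMe)2NMe2, so the annulation can only occur on Y1/Y6. The β-diketone comes from an intramolecular Claisen condensation (bond Y1–Y6, closes the seven-membered ring) between the furan-1 C3 methyl ester and a methyl ketone side chain on Xe.
4. C10 is set by Rh/(S)-BINAP 1,4-addition of the ring-W boronic acid to an enone attached at C11 by a benzylic Stille coupling. Furan 1 (bond C2–C3) and furan 2 (bond C2′–C3′) each come from a catalyst-controlled rhodium-carbene C–H insertion into a 4-methoxybenzyl ether of ring X, followed by equilibration to trans (base at C3, acid at C2′).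
5. Ring order: X (3,5-dihydroxybenzyl alcohol) → furan 2 → furan 1 → seven-membered ring → pyranone → ring Y.

Key step: step 17

Assumption: the enantiomers of Rh2(PTAD)4 (PTAD = N-phthaloyl-adamantylglycinate) and Rh2(PTTL)4 (PTTL = N-phthaloyl-tert-leucinate) are chosen to deliver cis-2′S,3′R in step 5 and cis-2S,3R in step 8; (S)-BINAP is written for the sense of induction needed (10R in step 14). For (S)-BINAP this follows the usual α-si-face model.

**Route**

Step 1
Reactants: 1 3,5-dihydroxybenzyl alcohol; 2 4-methoxybenzyl chloride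
Product: 3 [3,5-bis(4-methoxybenzyloxy)phenyl]methanol
Conditions: 2 (2.2 equiv), K2CO3, KI (cat.), DMF, 60 °C
Reagents that add atoms: none
Why: Williamson ether synthesis in which carbonate ionises only the two phenols, so the benzylic alcohol stays free and each 4-methoxybenzyl group becomes the C2–aryl unit of one dihydrofuran.

Step 2
Reactants: 3 [3,5-bis(4-methoxybenzyloxy)phenyl]methanol
Product: 4 [2,6-dibromo-3,5-bis(4-methoxybenzyloxy)phenyl]methanol
Conditions: NBS (2.05 equiv), MeCN, 0 °C → rt, dark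
Reagents that add atoms: N-bromosuccinimide, O=C1CCC(=O)N1Br
Why: Electrophilic aromatic bromination; ring X with two ether oxygens is far more activated than the anisole-type rings, and Xd and Xf (each para to one oxygen) should react before the flanked position Xb.

Step 3
Reactants: 4 [2,6-dibromo-3,5-bis(4-methoxybenzyloxy)phenyl]methanol
Product: 5 tert-butyl{[2,6-dibromo-3,5-bis(4-methoxybenzyloxy)phenyl]methoxy}dimethylsilane
Conditions: TBSCl, imidazole, DMF, rt
Reagents that add atoms: tert-butyldimethylsilyl chloride, CC(C)(C)[Si](C)(C)Cl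
Why: Silylation of the primary alcohol, which must be masked against the organolithium steps and against O–H insertion of the later carbenes.

Step 4
Reactants: 5 tert-butyl{[2,6-dibromo-3,5-bis(4-methoxybenzyloxy)phenyl]methoxy}dimethylsilane; 6 3,5-dimethoxybenzonitrile
Product: 9 hydrazone of [3-bromo-2-(tert-butyldimethylsilyloxymethyl)-4,6-bis(4-methoxybenzyloxy)phenyl](3,5-dimethoxyphenyl)methanone, via aryllithium 7 (not isolated), via N-H ketimine 8 (not isolated)
Conditions: n-BuLi (1.05 equiv), THF, −78 °C; 6, −78 → −40 °C; MeOH; N2H4·H2O (10 equiv), AcOH, EtOH, 70 °C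
Reagents that add atoms: hydrazine hydrate, NN.O
Why: Single bromine–lithium exchange on the symmetric dibromide, addition to the nitrile (which stops at the ketimine) and transimination with hydrazine should give the hydrazone without condensing hydrazine onto a doubly ortho-substituted benzophenone.

Step 5
Reactants: 9 hydrazone of [3-bromo-2-(tert-butyldimethylsilyloxymethyl)-4,6-bis(4-methoxybenzyloxy)phenyl](3,5-dimethoxyphenyl)methanone
Product: 11 (2S,3R)-5-bromo-4-[(tert-butyldimethylsilyloxy)methyl]-3-(3,5-dimethoxyphenyl)-6-(4-methoxybenzyloxy)-2-(4-methoxyphenyl)-2,3-dihydrobenzofuran (cis), via diaryldiazomethane 10 (not isolated)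
Conditions: activated MnO2 (10 equiv), CH2Cl2, 0 °C; filter; Rh2(PTAD)4 (1 mol %, antipode chosen for the 2S,3R product), CH2Cl2, −20 °C → rt
Reagents that add atoms: none
Why: Hydrazone dehydrogenation followed by donor/donor rhodium-carbene 1,5 C–H insertion into the 4-methoxybenzyl ether on Xc, the only C–H that closes a five-membered ring (the silyloxymethyl group could give only a four-membered ring); the concerted insertion should give the cis isomer with C3′ (R) set by the chiral carboxylate ligands.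

Step 6
Reactants: 11 (2S,3R)-5-bromo-4-[(tert-butyldimethylsilyloxy)methyl]-3-(3,5-dimethoxyphenyl)-6-(4-methoxybenzyloxy)-2-(4-methoxyphenyl)-2,3-dihydrobenzofuran; 12 dimethyl oxalate
Product: 14 methyl 2-oxo-2-[(2S,3R)-4-[(tert-butyldimethylsilyloxy)methyl]-3-(3,5-dimethoxyphenyl)-6-(4-methoxybenzyloxy)-2-(4-methoxyphenyl)-2,3-dihydrobenzofuran-5-yl]acetate, via aryllithium 13 (not isolated)
Conditions: n-BuLi (1.05 equiv), THF, −78 °C; cannulate into 12 (4 equiv), THF, −78 °C; AcOH
Reagents that add atoms: none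
Why: Bromine–lithium exchange at the hindered Xf position followed by acylation with excess oxalate diester, which should stop at the α-keto ester because the tetrahedral adduct persists at −78 °C.

Step 7
Reactants: 14 methyl 2-oxo-2-[(2S,3R)-4-[(tert-butyldimethylsilyloxy)methyl]-3-(3,5-dimethoxyphenyl)-6-(4-methoxybenzyloxy)-2-(4-methoxyphenyl)-2,3-dihydrobenzofuran-5-yl]acetate
Product: 16 methyl 2-diazo-2-[(2S,3R)-4-[(tert-butyldimethylsilyloxy)methyl]-3-(3,5-dimethoxyphenyl)-6-(4-methoxybenzyloxy)-2-(4-methoxyphenyl)-2,3-dihydrobenzofuran-5-yl]acetate, via tosylhydrazone 15 (not isolated)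
Conditions: TsNHNH2 (1.3 equiv), MeOH, 50 °C; evaporate; DBU (1.5 equiv), CH2Cl2, 0 °C → rt
Reagents that add atoms: 4-methylbenzenesulfonohydrazide, Cc1ccc(S(=O)(=O)NN)cc1
Why: Tosylhydrazone formation at the activated keto group and Bamford–Stevens elimination of sulfinate, the standard route from aryl glyoxylates to aryldiazoacetates.

Step 8
Reactants: 16 methyl 2-diazo-2-[(2S,3R)-4-[(tert-butyldimethylsilyloxy)methyl]-3-(3,5-dimethoxyphenyl)-6-(4-methoxybenzyloxy)-2-(4-methoxyphenyl)-2,3-dihydrobenzofuran-5-yl]acetate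
Product: 17 methyl (2S,3R,5R,6S)-4-[(tert-butyldimethylsilyloxy)methyl]-5-(3,5-dimethoxyphenyl)-2,6-bis(4-methoxyphenyl)-2,3,5,6-tetrahydrobenzo[1,2-b:5,4-b′]difuran-3-carboxylate (furan 1 cis; furan 2 cis)
Conditions: Rh2(PTTL)4 (1 mol %, of the handedness required for 17), toluene, −60 → −20 °C
Reagents that add atoms: none
Why: Donor/acceptor rhodium-carbene intramolecular 1,5 C–H insertion into the remaining 4-methoxybenzyl ether on Xa, expected to give the cis-2,3 ester with C2 (S) set by the catalyst, the existing stereocentres being remote from the carbene.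

Step 9
Reactants: 17 methyl (2S,3R,5R,6S)-4-[(tert-butyldimethylsilyloxy)methyl]-5-(3,5-dimethoxyphenyl)-2,6-bis(4-methoxyphenyl)-2,3,5,6-tetrahydrobenzo[1,2-b:5,4-b′]difuran-3-carboxylate
Product: 18 methyl (2S,3S,5R,6S)-4-[(tert-butyldimethylsilyloxy)methyl]-5-(3,5-dimethoxyphenyl)-2,6-bis(4-methoxyphenyl)-2,3,5,6-tetrahydrobenzo[1,2-b:5,4-b′]difuran-3-carboxylate (furan 1 trans; furan 2 cis)
Conditions: NaOMe (0.3 equiv), MeOH/THF, 0 °C → rt
Reagents that add atoms: none
Why: Base-mediated epimerisation through the ester enolate inverts only C3 and should give the more stable trans ester, with C2 (S) kept as the anchor for furan 1.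

Step 10
Reactants: 18 methyl (2S,3S,5R,6S)-4-[(tert-butyldimethylsilyloxy)methyl]-5-(3,5-dimethoxyphenyl)-2,6-bis(4-methoxyphenyl)-2,3,5,6-tetrahydrobenzo[1,2-b:5,4-b′]difuran-3-carboxylate
Product: 19 methyl (2S,3S,5R,6S)-4-(bromomethyl)-5-(3,5-dimethoxyphenyl)-2,6-bis(4-methoxyphenyl)-2,3,5,6-tetrahydrobenzo[1,2-b:5,4-b′]difuran-3-carboxylate
Conditions: Ph3PBr2 (1.5 equiv), CH2Cl2, rt
Reagents that add atoms: dibromotriphenylphosphorane, BrP(Br)(c1ccccc1)(c1ccccc1)c1ccccc1
Why: Direct conversion of the silyl ether into the bromide through an alkoxyphosphonium ion (Appel-type), which avoids the free hydroxy ester that would lactonise onto the neighbouring C3 ester.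

Step 11
Reactants: 19 methyl (2S,3S,5R,6S)-4-(bromomethyl)-5-(3,5-dimethoxyphenyl)-2,6-bis(4-methoxyphenyl)-2,3,5,6-tetrahydrobenzo[1,2-b:5,4-b′]difuran-3-carboxylate
Product: 20 methyl (2S,3S,5R,6R)-4-(bromomethyl)-5-(3,5-dimethoxyphenyl)-2,6-bis(4-methoxyphenyl)-2,3,5,6-tetrahydrobenzo[1,2-b:5,4-b′]difuran-3-carboxylate (both furans trans)
Conditions: TFA (10 vol %), CH2Cl2, 0 °C → rt
Reagents that add atoms: none
Why: Acid-mediated epimerisation by reversible ionisation of the C2′–O bond to the 4-methoxybenzylic cation and reclosure should give the trans-2′,3′ furan while C3′ (R) is untouched; furan 1 is already trans and its C2 cation is disfavoured by the ester on C3, and no acid-labile benzyl ether is left.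

Step 12
Reactants: 21 (E)-1,2-bis(tributylstannyl)ethene; 22 acetyl chloride
Product: 23 (E)-4-(tributylstannyl)but-3-en-2-one
Conditions: AlCl3 (1.0 equiv), CH2Cl2, −78 → 0 °C
Reagents that add atoms: none
Why: Friedel–Crafts-type ipso acyl-destannylation of the vinylstannane with retention of the E geometry, the second stannyl group being deactivated by the new acyl group.

Step 13
Reactants: 20 methyl (2S,3S,5R,6R)-4-(bromomethyl)-5-(3,5-dimethoxyphenyl)-2,6-bis(4-methoxyphenyl)-2,3,5,6-tetrahydrobenzo[1,2-b:5,4-b′]difuran-3-carboxylate; 23 (E)-4-(tributylstannyl)but-3-en-2-one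
Product: 24 methyl (2S,3S,5R,6R)-5-(3,5-dimethoxyphenyl)-2,6-bis(4-methoxyphenyl)-4-[(E)-4-oxopent-2-enyl]-2,3,5,6-tetrahydrobenzo[1,2-b:5,4-b′]difuran-3-carboxylate
Conditions: Pd2(dba)3 (2.5 mol %), P(2-furyl)3 (10 mol %), THF, 60 °C
Reagents that add atoms: none
Why: Stille coupling of a benzylic bromide with a β-stannyl enone under neutral conditions, which tolerates the enolisable C3 ester and forms the C11–C10 bond with the E alkene retained.

Step 14
Reactants: 24 methyl (2S,3S,5R,6R)-5-(3,5-dimethoxyphenyl)-2,6-bis(4-methoxyphenyl)-4-[(E)-4-oxopent-2-enyl]-2,3,5,6-tetrahydrobenzo[1,2-b:5,4-b′]difuran-3-carboxylate; 25 2,4-dimethoxyphenylboronic acid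
Product: 26 methyl (2S,3S,5R,6R)-4-[(2R)-2-(2,4-dimethoxyphenyl)-4-oxopentyl]-5-(3,5-dimethoxyphenyl)-2,6-bis(4-methoxyphenyl)-2,3,5,6-tetrahydrobenzo[1,2-b:5,4-b′]difuran-3-carboxylate
Conditions: 25 (3 equiv), [Rh(OH)((S)-binap)]2 (1.5 mol %), 1,4-dioxane/H2O (10:1), 40 °C
Reagents that add atoms: none
Why: Hayashi–Miyaura rhodium-catalysed asymmetric 1,4-addition of the arylboronic acid to the acyclic E enone, in which the BINAP ligand selects the enone face and so sets C10 independently of the remote furan stereocentres.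

Step 15
Reactants: 26 methyl (2S,3S,5R,6R)-4-[(2R)-2-(2,4-dimethoxyphenyl)-4-oxopentyl]-5-(3,5-dimethoxyphenyl)-2,6-bis(4-methoxyphenyl)-2,3,5,6-tetrahydrobenzo[1,2-b:5,4-b′]difuran-3-carboxylate
Product: 27 seven-membered-ring β-diketone (Y1 enol form; acetyl on Y6; 2S,3S,10S,2′R,3′R)
Conditions: NaOMe (3 equiv), THF/MeOH (5:1), 60 °C; AcOH
Reagents that add atoms: none
Why: Intramolecular Claisen (Dieckmann-type ketone–ester) condensation under equilibrating alkoxide conditions, where attack by Y6 closes the seven-membered ring (attack by the methyl group would need a nine-membered ring) and deprotonation of the β-diketone drives the equilibrium; C3 stays trans as the thermodynamic epimer.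

Step 16
Reactants: 27 seven-membered-ring β-diketone; 28 N,N-dimethylacetamide dimethyl acetal
Product: 30 cycloheptene-fused 2-methyl-4-pyranone on the bis-dihydrofuran core (2S,3S,10S,2′R,3′R), via enaminone 29 (not isolated)
Conditions: 28 (4 equiv), toluene, 100 °C; evaporate; AcOH, 80 °C
Reagents that add atoms: none
Why: Amide-acetal condensation can occur only at the acetyl methyl group (Y6 and C3 are methines), and acid-promoted addition–elimination of the Y1 enol oxygen onto the enaminone then closes the pyranone as in chromone synthesis, so the ring grows only on the Y1/Y6 edge.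

Step 17
Reactants: 30 cycloheptene-fused 2-methyl-4-pyranone on the bis-dihydrofuran core
Product: 33 hexamethyl ether of the target with free hydroxyls on Y3 and Y5 (2S,3S,10S,2′R,3′R), via triketone 31 (not isolated), via aldol adduct 32 (not isolated)
Conditions: Ba(OH)2·8H2O (4 equiv), degassed 1,4-dioxane/H2O (3:1), 70 °C, Ar; then 1 M HCl to pH 3, 0 °C
Reagents that add atoms: water, O (delivered as hydroxide; it supplies the oxygen on Y3)
Why: Hydroxide adds to the pyranone at the methyl-bearing carbon Y3 (attack at Y1 leads to the same chain) and the ring opens to the barium-chelated 1,3,5-triketone 31, a masked triketide whose starter carbonyl is the ring ketone Y1. The enolate of the terminal methyl ketone (Y2) then adds to Y1 in a 6-(enolendo)-exo-trig aldol that closes ring Y (bond Y1–Y2) to give 32, and loss of water with enolisation of the Y3 and Y5 carbonyls should deliver the resorcinol irreversibly. The closest known reaction is the barium hydroxide conversion of 2,6-dimethyl-4-pyranone, through diacetylacetone, into orcinol. No stereocentre is created; C3 is epimerisable while it is α to Y1, but the trans relation to the C2 aryl group is the thermodynamic one and is fixed once ring Y is aromatic. The step needs the Y2→Y1 aldol to win over a C3→Y3 aldol, over hydroxide retro-Claisen cleavage and over β-elimination of the Xa aryloxide from C2: the first would build a quaternary spiro centre that cannot aromatise and so stays reversible, barium chelation and the moderate temperature limit chain cleavage, and the elimination is the reverse of a 5-endo-trig closure in which the C2–O bond lies near the nodal plane of the C3 enolate.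

Step 18
Reactants: 33 hexamethyl ether of the target
Product: 34 target CNP0154047.3 (2S,3S,10S,2′R,3′R)
Conditions: BBr3 (15 equiv), CH2Cl2, −78 °C → rt; MeOH, then H2O
Reagents that add atoms: none
Why: Lewis-acid cleavage of the six aryl methyl ethers via aryloxyboranes; any reversible opening of the C2–O or C2′–O bonds under these conditions returns the trans dihydrofurans, which are already the thermodynamic isomers.

**Compound list**

1 | 3,5-dihydroxybenzyl alcohol | OCc1cc(O)cc(O)c1 | starting material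
2 | 4-methoxybenzyl chloride | COc1ccc(CCl)cc1 | starting material
3 | [3,5-bis(4-methoxybenzyloxy)phenyl]methanol | OCc1cc(OCc2ccc(OC)cc2)cc(OCc2ccc(OC)cc2)c1 | intermediate
4 | [2,6-dibromo-3,5-bis(4-methoxybenzyloxy)phenyl]methanol | OCc1c(Br)c(OCc2ccc(OC)cc2)cc(OCc2ccc(OC)cc2)c1Br | intermediate
5 | tert-butyl{[2,6-dibromo-3,5-bis(4-methoxybenzyloxy)phenyl]methoxy}dimethylsilane | CC(C)(C)[Si](C)(C)OCc1c(Br)c(OCc2ccc(OC)cc2)cc(OCc2ccc(OC)cc2)c1Br | intermediate
6 | 3,5-dimethoxybenzonitrile | COc1cc(C#N)cc(OC)c1 | starting material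
7 | aryllithium from 5 (lithium on Xd, bromine kept on Xf; not isolated) | CC(C)(C)[Si](C)(C)OCc1c([Li])c(OCc2ccc(OC)cc2)cc(OCc2ccc(OC)cc2)c1Br | intermediate
8 | N-H ketimine, [3-bromo-2-(tert-butyldimethylsilyloxymethyl)-4,6-bis(4-methoxybenzyloxy)phenyl](3,5-dimethoxyphenyl)methanimine (not isolated) | CC(C)(C)[Si](C)(C)OCc1c(C(=N)c2cc(OC)cc(OC)c2)c(OCc2ccc(OC)cc2)cc(OCc2ccc(OC)cc2)c1Br | intermediate
9 | hydrazone of [3-bromo-2-(tert-butyldimethylsilyloxymethyl)-4,6-bis(4-methoxybenzyloxy)phenyl](3,5-dimethoxyphenyl)methanone | CC(C)(C)[Si](C)(C)OCc1c(C(=NN)c2cc(OC)cc(OC)c2)c(OCc2ccc(OC)cc2)cc(OCc2ccc(OC)cc2)c1Br | intermediate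
10 | diaryldiazomethane from 9 (not isolated) | CC(C)(C)[Si](C)(C)OCc1c(C(=[N+]=[N-])c2cc(OC)cc(OC)c2)c(OCc2ccc(OC)cc2)cc(OCc2ccc(OC)cc2)c1Br | intermediate
11 | (2S,3R)-5-bromo-4-[(tert-butyldimethylsilyloxy)methyl]-3-(3,5-dimethoxyphenyl)-6-(4-methoxybenzyloxy)-2-(4-methoxyphenyl)-2,3-dihydrobenzofuran (furan 2, cis) | COc1ccc(COc2cc3c(c(CO[Si](C)(C)C(C)(C)C)c2Br)[C@@H](c2cc(OC)cc(OC)c2)[C@@H](c2ccc(OC)cc2)O3)cc1 | intermediate
12 | dimethyl oxalate | COC(=O)C(=O)OC | starting material
13 | aryllithium from 11 (lithium on Xf; not isolated) | COc1ccc(COc2cc3c(c(CO[Si](C)(C)C(C)(C)C)c2[Li])[C@@H](c2cc(OC)cc(OC)c2)[C@@H](c2ccc(OC)cc2)O3)cc1 | intermediate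
14 | methyl 2-oxo-2-[(2S,3R)-4-[(tert-butyldimethylsilyloxy)methyl]-3-(3,5-dimethoxyphenyl)-6-(4-methoxybenzyloxy)-2-(4-methoxyphenyl)-2,3-dihydrobenzofuran-5-yl]acetate | COc1ccc(COc2cc3c(c(CO[Si](C)(C)C(C)(C)C)c2C(=O)C(=O)OC)[C@@H](c2cc(OC)cc(OC)c2)[C@@H](c2ccc(OC)cc2)O3)cc1 | intermediate
15 | tosylhydrazone of 14 (not isolated) | COc1ccc(COc2cc3c(c(CO[Si](C)(C)C(C)(C)C)c2C(=NNS(=O)(=O)c2ccc(C)cc2)C(=O)OC)[C@@H](c2cc(OC)cc(OC)c2)[C@@H](c2ccc(OC)cc2)O3)cc1 | intermediate
16 | methyl 2-diazo-2-[(2S,3R)-4-[(tert-butyldimethylsilyloxy)methyl]-3-(3,5-dimethoxyphenyl)-6-(4-methoxybenzyloxy)-2-(4-methoxyphenyl)-2,3-dihydrobenzofuran-5-yl]acetate | COc1ccc(COc2cc3c(c(CO[Si](C)(C)C(C)(C)C)c2C(=[N+]=[N-])C(=O)OC)[C@@H](c2cc(OC)cc(OC)c2)[C@@H](c2ccc(OC)cc2)O3)cc1 | intermediate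
17 | methyl (2S,3R,5R,6S)-4-[(tert-butyldimethylsilyloxy)methyl]-5-(3,5-dimethoxyphenyl)-2,6-bis(4-methoxyphenyl)-2,3,5,6-tetrahydrobenzo[1,2-b:5,4-b′]difuran-3-carboxylate (furan 1 cis 2S,3R; furan 2 cis 2′S,3′R) | COc1ccc([C@H]2Oc3cc4c(c(CO[Si](C)(C)C(C)(C)C)c3[C@H]2C(=O)OC)[C@@H](c2cc(OC)cc(OC)c2)[C@@H](c2ccc(OC)cc2)O4)cc1 | intermediate
18 | methyl (2S,3S,5R,6S)-4-[(tert-butyldimethylsilyloxy)methyl]-5-(3,5-dimethoxyphenyl)-2,6-bis(4-methoxyphenyl)-2,3,5,6-tetrahydrobenzo[1,2-b:5,4-b′]difuran-3-carboxylate (furan 1 trans 2S,3S; furan 2 cis 2′S,3′R) | COc1ccc([C@H]2Oc3cc4c(c(CO[Si](C)(C)C(C)(C)C)c3[C@@H]2C(=O)OC)[C@@H](c2cc(OC)cc(OC)c2)[C@@H](c2ccc(OC)cc2)O4)cc1 | intermediate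
19 | methyl (2S,3S,5R,6S)-4-(bromomethyl)-5-(3,5-dimethoxyphenyl)-2,6-bis(4-methoxyphenyl)-2,3,5,6-tetrahydrobenzo[1,2-b:5,4-b′]difuran-3-carboxylate (furan 1 trans; furan 2 cis) | COc1ccc([C@H]2Oc3cc4c(c(CBr)c3[C@@H]2C(=O)OC)[C@@H](c2cc(OC)cc(OC)c2)[C@@H](c2ccc(OC)cc2)O4)cc1 | intermediate
20 | methyl (2S,3S,5R,6R)-4-(bromomethyl)-5-(3,5-dimethoxyphenyl)-2,6-bis(4-methoxyphenyl)-2,3,5,6-tetrahydrobenzo[1,2-b:5,4-b′]difuran-3-carboxylate (furan 1 trans 2S,3S; furan 2 trans 2′R,3′R) | COc1ccc([C@H]2Oc3cc4c(c(CBr)c3[C@@H]2C(=O)OC)[C@@H](c2cc(OC)cc(OC)c2)[C@H](c2ccc(OC)cc2)O4)cc1 | intermediate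
21 | (E)-1,2-bis(tributylstannyl)ethene | CCCC[Sn](CCCC)(CCCC)/C=C/[Sn](CCCC)(CCCC)CCCC | starting material
22 | acetyl chloride | CC(=O)Cl | starting material
23 | (E)-4-(tributylstannyl)but-3-en-2-one | CC(=O)/C=C/[Sn](CCCC)(CCCC)CCCC | intermediate
24 | methyl (2S,3S,5R,6R)-5-(3,5-dimethoxyphenyl)-2,6-bis(4-methoxyphenyl)-4-[(E)-4-oxopent-2-enyl]-2,3,5,6-tetrahydrobenzo[1,2-b:5,4-b′]difuran-3-carboxylate | COc1ccc([C@H]2Oc3cc4c(c(C/C=C/C(C)=O)c3[C@@H]2C(=O)OC)[C@@H](c2cc(OC)cc(OC)c2)[C@H](c2ccc(OC)cc2)O4)cc1 | intermediate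
25 | 2,4-dimethoxyphenylboronic acid | COc1ccc(B(O)O)c(OC)c1 | starting material
26 | methyl (2S,3S,5R,6R)-4-[(2R)-2-(2,4-dimethoxyphenyl)-4-oxopentyl]-5-(3,5-dimethoxyphenyl)-2,6-bis(4-methoxyphenyl)-2,3,5,6-tetrahydrobenzo[1,2-b:5,4-b′]difuran-3-carboxylate | COc1ccc([C@H]2Oc3cc4c(c(C[C@H](CC(C)=O)c5ccc(OC)cc5OC)c3[C@@H]2C(=O)OC)[C@@H](c2cc(OC)cc(OC)c2)[C@H](c2ccc(OC)cc2)O4)cc1 | intermediate
27 | seven-membered-ring β-diketone, drawn as the Y1 enol with acetyl on Y6 (2S,3S,10S,2′R,3′R) | COc1ccc([C@H]2Oc3cc4c(c5c3[C@@H]2C(O)=C(C(C)=O)[C@H](c2ccc(OC)cc2OC)C5)[C@@H](c2cc(OC)cc(OC)c2)[C@H](c2ccc(OC)cc2)O4)cc1 | intermediate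
28 | N,N-dimethylacetamide dimethyl acetal | CN(C)C(C)(OC)OC | starting material
29 | enaminone, Y6–C(=O)–CH=C(CH3)NMe2 on the enolised seven-membered ketone (not isolated) | COc1ccc([C@H]2Oc3cc4c(c5c3[C@@H]2C(O)=C(C(=O)/C=C(\C)N(C)C)[C@H](c2ccc(OC)cc2OC)C5)[C@@H](c2cc(OC)cc(OC)c2)[C@H](c2ccc(OC)cc2)O4)cc1 | intermediate
30 | cycloheptene-fused 2-methyl-4-pyranone on the bis-dihydrofuran core (2S,3S,10S,2′R,3′R) | COc1ccc([C@H]2Oc3cc4c(c5c3[C@@H]2C2=C(C(=O)C=C(C)O2)[C@H](c2ccc(OC)cc2OC)C5)[C@@H](c2cc(OC)cc(OC)c2)[C@H](c2ccc(OC)cc2)O4)cc1 | intermediate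
31 | 1,3,5-triketone, Y1(=O)–Y6H–Y5(=O)–Y4H2–Y3(=O)–Y2H3, Y6 unassigned, other centres as in 30 (not isolated) | COc1ccc([C@H]2Oc3cc4c(c5c3[C@@H]2C(=O)C(C(=O)CC(C)=O)[C@H](c2ccc(OC)cc2OC)C5)[C@@H](c2cc(OC)cc(OC)c2)[C@H](c2ccc(OC)cc2)O4)cc1 | intermediate
32 | aldol adduct with ring Y closed as a hydroxy-cyclohexanedione, Y1 and Y6 unassigned, other centres as in 30 (not isolated) | COc1ccc([C@H]2Oc3cc4c(c5c3[C@@H]2C2(O)CC(=O)CC(=O)C2[C@H](c2ccc(OC)cc2OC)C5)[C@@H](c2cc(OC)cc(OC)c2)[C@H](c2ccc(OC)cc2)O4)cc1 | intermediate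
33 | hexamethyl ether of the target with free hydroxyls on Y3 and Y5 (2S,3S,10S,2′R,3′R) | COc1ccc([C@H]2Oc3cc4c(c5c3[C@@H]2c2cc(O)cc(O)c2[C@H](c2ccc(OC)cc2OC)C5)[C@@H](c2cc(OC)cc(OC)c2)[C@H](c2ccc(OC)cc2)O4)cc1 | intermediate
34 | CNP0154047.3, octaphenol (2S,3S,10S,2′R,3′R; both dihydrofurans trans) | Oc1ccc([C@H]2Oc3cc4c(c5c3[C@@H]2c2cc(O)cc(O)c2[C@H](c2ccc(O)cc2O)C5)[C@@H](c2cc(O)cc(O)c2)[C@H](c2ccc(O)cc2)O4)cc1 | target

**Step count**

Total: 18 steps. Longest linear sequence: 17 steps (steps 1–11 and 13–18); step 12 is a one-step side branch.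

**Steps most likely to fail**

Step 17. The hydroxide may cleave the polyketone chain by retro-Claisen attack, or the Xa aryloxide may be lost from C2 by β-elimination, faster than the aldol at the hindered Y1 carbonyl. Fallback: set out from 27 and make the chain by C–C bond formation instead of by ring opening. Treat 27 with LiN(i-Pr)2 (3.2 equiv) in THF at −78 °C to form the dianion at the terminal acetyl methyl group, acylate it with N-methoxy-N-methylacetamide, and isolate the triketone 31 after an acetic acid quench. Cyclise 31 with K2CO3 in methanol at 0 °C → rt, without hot aqueous hydroxide, and come back to the route at 33. This fallback makes no compound outside the list (F0).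

Step 5. The chiral dirhodium carboxylate may show poor facial selectivity toward a diaryl carbene flanked by two ortho substituents. Fallback: set out from 9, oxidise to 10 as before and decompose it with the achiral catalyst Rh2(esp)2 in CH2Cl2. This should give the racemic cis dihydrobenzofuran, that is 11 together with its enantiomer, (2R,3S)-5-bromo-4-[(tert-butyldimethylsilyloxy)methyl]-3-(3,5-dimethoxyphenyl)-6-(4-methoxybenzyloxy)-2-(4-methoxyphenyl)-2,3-dihydrobenzofuran F1. The two are separated by preparative chromatography on a chiral stationary phase, and the route is rejoined at 11.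

Step 15. The seven-membered Claisen closure may stall because the C3 ester is held as its enolate, or because saponification competes. Fallback: set out from 26 and acylate under soft enolisation instead. Saponify with LiOH in THF/H2O to the carboxylic acid F2, convert it with pentafluorophenol and EDC·HCl into the pentafluorophenyl ester F3, and treat F3 with MgBr2·OEt2 and i-Pr2NEt in CH2Cl2. The magnesium enolate of the methyl ketone should then be C-acylated intramolecularly, and the route is rejoined at 27.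

**Further compounds**

F0 | step 17 | none | none
F1 | step 5 | (2R,3S)-5-bromo-4-[(tert-butyldimethylsilyloxy)methyl]-3-(3,5-dimethoxyphenyl)-6-(4-methoxybenzyloxy)-2-(4-methoxyphenyl)-2,3-dihydrobenzofuran (enantiomer of 11) | COc1ccc(COc2cc3c(c(CO[Si](C)(C)C(C)(C)C)c2Br)[C@H](c2cc(OC)cc(OC)c2)[C@H](c2ccc(OC)cc2)O3)cc1
F2 | step 15 | (2S,3S,5R,6R)-4-[(2R)-2-(2,4-dimethoxyphenyl)-4-oxopentyl]-5-(3,5-dimethoxyphenyl)-2,6-bis(4-methoxyphenyl)-2,3,5,6-tetrahydrobenzo[1,2-b:5,4-b′]difuran-3-carboxylic acid | COc1ccc([C@H]2Oc3cc4c(c(C[C@H](CC(C)=O)c5ccc(OC)cc5OC)c3[C@@H]2C(=O)O)[C@@H](c2cc(OC)cc(OC)c2)[C@H](c2ccc(OC)cc2)O4)cc1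
F3 | step 15 | pentafluorophenyl ester of F2 | COc1ccc([C@H]2Oc3cc4c(c(C[C@H](CC(C)=O)c5ccc(OC)cc5OC)c3[C@@H]2C(=O)Oc2c(F)c(F)c(F)c(F)c2F)[C@@H](c2cc(OC)cc(OC)c2)[C@H](c2ccc(OC)cc2)O4)cc1
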